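The ten-membered ring C1–C10 is disconnected at C8–C9. C6 (lactone oxygen) and C1 (epoxide carbon) lie 1,6 across the ring; the two-carbon units C7–C8 and C10–C9 hang on them and the cis C4=C5 alkene sits in the other bridge, which is the imprint of a cyclohexene C1–C6 enlarged by four atoms. An anionic oxy-Cope rearrangement of a carvone-derived trans-1-alkenyl-6-isopropenylcyclohex-2-en-1-ol therefore forms the ring, the C6 carbonyl, both alkene geometries and the C8 stereocentre at once. The C8 hydroxyl then directs C7 alkylation and C6 reduction and becomes the isobutyrate; epoxidation and C15 oxidation finish the target.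

Key step: step 9

Remark: ring-expanded compounds carry the locants of the target (ring C1–C10, C14 on C10, C15 on C4, C11–C13 in the lactone arm), the target is read from its SMILES as 1R,3S,6R,7R,8R,10R, and (S)-carvone is chosen because the carbonyl/alkene transposition of step 2 turns its 5S centre into the 5R centre of trans-carveol 4.

Step 1
Reactants: 1 (S)-carvone
Product: 2 (1S,4S,6S)-1-methyl-4-(prop-1-en-2-yl)-7-oxabicyclo[4.1.0]heptan-2-one (epoxide trans to isopropenyl)
Conditions: 30% H2O2, NaOH (0.3 equiv), MeOH, 0 °C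
Reagents that add atoms: hydrogen peroxide, OO
Why: Weitz–Scheffer epoxidation touches only the enone, and hydroperoxide adds to the β-carbon on the face away from the isopropenyl group, which sets the configuration of the future C3–O bond.

Step 2
Reactants: 2 carvone oxide
Product: 4 (1S,5R)-2-methyl-5-(prop-1-en-2-yl)cyclohex-2-en-1-ol (trans-carveol), via epoxy hydrazone 3 (not isolated)
Conditions: N2H4·H2O, AcOH (cat.), MeOH, 0 °C to rt
Reagents that add atoms: none
Why: Wharton transposition, in which the hydrazone opens the epoxide and loses N2 so that the surviving C–O bond becomes the allylic alcohol with unchanged configuration, trans to the isopropenyl group.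

Step 3
Reactants: 4 trans-carveol
Product: 5 tert-butyldimethylsilyl ether of 4
Conditions: TBSCl, imidazole, DMF, rt
Reagents that add atoms: tert-butyldimethylsilyl chloride, CC(C)(C)[Si](C)(C)Cl
Why: Routine silylation of a secondary allylic alcohol gives an ether that tolerates organolithiums, KH and amide bases and is removed last.

Step 4
Reactants: 5 silyl ether
Product: 6 (4S,6R)-4-(tert-butyldimethylsilyloxy)-3-methyl-6-(prop-1-en-2-yl)cyclohex-2-en-1-one
Conditions: CrO3, 3,5-dimethylpyrazole, CH2Cl2, −20 °C
Reagents that add atoms: chromium trioxide, O=[Cr](=O)=O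
Why: Allylic oxidation by the hexavalent chromium–pyrazole complex should convert the only ring allylic CH2 into the enone carbonyl, and the cold non-basic medium should leave the α-stereocentre and the unconjugated isopropenyl group untouched.

Step 5
Reactants: 7 4-methoxybenzyl alcohol; 8 trichloroethylene
Product: 9 1-{[(E)-1,2-dichloroethenyl]oxymethyl}-4-methoxybenzene
Conditions: KH, THF, 0 °C; then 8, −50 °C to rt
Reagents that add atoms: none
Why: The potassium alkoxide dehydrochlorinates trichloroethylene and adds anti to the dichloroacetylene so formed, the standard entry to 1,2-dichlorovinyl ethers.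

Step 6
Reactants: 9 dichlorovinyl ether
Product: 11 1-(ethynyloxymethyl)-4-methoxybenzene (4-methoxybenzyl ethynyl ether), via lithium alkoxyacetylide 10 (not isolated)
Conditions: n-BuLi (2.2 equiv), THF, −78 to −40 °C; MeOH, −78 °C; solution kept cold and used at once
Reagents that add atoms: none
Why: Dehydrochlorination and chlorine–lithium exchange give the lithium alkoxyacetylide, and cold protonation releases the terminal ynol ether, which is not warmed because benzylic ynol ethers rearrange thermally.

Step 7
Reactants: 11 ynol ether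
Product: 13 1-{[(E)-2-iodoethenyl]oxymethyl}-4-methoxybenzene, via alkenylzirconocene chloride 12 (not isolated)
Conditions: Cp2Zr(H)Cl (1.1 equiv), THF, 0 °C to rt; then I2, −20 °C
Reagents that add atoms: iodine, II
Why: Hydrozirconation is a syn addition that places zirconium on the terminal carbon and iodinolysis of the C–Zr bond goes with retention, so the E enol ether geometry is fixed.

Step 8
Reactants: 13 alkenyl iodide; 6 enone
Product: 15 (1R,4S,6R)-4-(tert-butyldimethylsilyloxy)-1-[(E)-2-(4-methoxybenzyloxy)ethenyl]-3-methyl-6-(prop-1-en-2-yl)cyclohex-2-en-1-ol, via alkenyllithium 14 (not isolated)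
Conditions: t-BuLi (2.05 equiv), Et2O, −78 °C; then 6, THF, −78 °C; H2O
Reagents that add atoms: none
Why: Iodine–lithium exchange keeps the E geometry, and the alkenyllithium should add 1,2 to the enone on the face opposite the pseudo-equatorial isopropenyl group, giving the trans-1,2-dialkenyl carbinol (1R) with the hydroxyl cis to isopropenyl.

Step 9
Reactants: 15 dialkenyl carbinol
Product: 18 (2Z,4S,6E,9R)-4-(tert-butyldimethylsilyloxy)-9-(4-methoxybenzyloxy)-3,7-dimethylcyclodeca-2,6-dien-1-one (target locants: C6 ketone; 4Z; 1(10)E; 3S; 8R), via potassium alkoxide 16 (not isolated), via potassium enolate 17 (not isolated)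
Conditions: KH, 18-crown-6, THF, 0 °C to rt; then AcOH, THF, −78 °C
Reagents that add atoms: none
Why: The crown-ether-separated alkoxide 16 undergoes a concerted, alkoxide-accelerated [3,3] sigmatropic shift (anionic oxy-Cope rearrangement, well established for trans-1,2-dialkenylcyclohexanols) in which C8–C9 forms as C1–C6 breaks, giving enolate 17 and, on cold protonation, ketone 18. The ten-membered ring is not closed end to end but arises by four-atom expansion of the cyclohexene through a six-membered chair transition state, so no medium-ring cyclisation entropy is paid. C8 is the only new stereocentre and is set by chirality transfer from the carbinol carbon and C1: both ring bonds are equatorial on the chair and the E enol ether places the C8 oxygen equatorial, which should give 8R beside the existing 3S. The same chair turns the equatorial C1–C2 bond into the E C1=C10 alkene and carries the ring cis alkene over as C4=C5. The step needs chair over boat and reaction of the exocyclic alkenyl arm rather than the ring alkene; the trans diequatorial arms make the chair easy to reach, whereas a shift through the ring alkene would need a strained bicyclic boat. In 17 as formed the C8–O bond lies close to the enolate plane, which slows β-elimination, and the enolate is protonated cold as soon as the rearrangement is complete.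

Step 10
Reactants: 18 ketone
Product: 19 (2Z,4S,6E,9R)-4-(tert-butyldimethylsilyloxy)-9-hydroxy-3,7-dimethylcyclodeca-2,6-dien-1-one
Conditions: DDQ, CH2Cl2/pH 7 buffer, 0 °C
Reagents that add atoms: none
Why: Oxidative cleavage of the 4-methoxybenzyl ether under buffered neutral conditions frees the C8 hydroxyl without acid or base that could dehydrate the β-hydroxy ketone or touch the allylic silyl ether.

Step 11
Reactants: 19 β-hydroxy ketone; 20 tert-butyl bromoacetate
Product: 22 tert-butyl ester of the (3S,7R,8R)-C7-acetic acid derived from 19 (CH2CO2t-Bu on C7 and cis to the C8 hydroxyl), via dilithium alkoxide enolate 21 (not isolated)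
Conditions: LiN(i-Pr)2 (2.4 equiv), THF, −78 to −45 °C; 20, DMPU, −78 to −45 °C; AcOH, −78 °C
Reagents that add atoms: none
Why: Fráter–Seebach-type alkylation in which the lithium alkoxide and the C6–C7 enolate (C7 is the only enolisable α-position) share lithium in a six-membered chelate that holds the C8–O bond in the enolate plane, so the bromide is attacked on the face opposite C9 and the arm ends up cis to the C8 oxygen (7R), while an oxido group cannot be lost by β-elimination and the tert-butyl ester resists attack by it.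

Step 12
Reactants: 22 hydroxy keto ester; 23 isobutyraldehyde
Product: 25 (3S,6R,7S,8R) hydroxy ester with C6–OH free and O8 as the 2-methylpropanoate (C7 geometry unchanged; its label is 7S only because the priorities change), via isobutyraldehyde hemiacetal 24 (not isolated)
Conditions: SmI2 (0.3 equiv), THF, −10 °C, 23 in excess
Reagents that add atoms: none
Why: Evans–Tishchenko reduction in which the C8 hemiacetal, held with the C6 carbonyl on trivalent samarium, transfers hydride to the carbonyl face syn to the C8 oxygen, which should give the 1,3-anti C6 alcohol (6R, trans to the C7 arm), puts the isobutyrate on O8 and leaves O6 as the only free hydroxyl.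

Step 13
Reactants: 25 hydroxy ester
Product: 26 (3S,6R,7R,8R) trans-fused 6,12-lactone bearing 3-OTBS and 8-O-isobutyrate (1(10)E,4Z-diene)
Conditions: CSA (0.1 equiv), CH2Cl2, rt
Reagents that add atoms: none
Why: Acid-catalysed transesterification of the γ-hydroxy tert-butyl ester closes the five-membered lactone (5-exo-trig at the ester carbonyl) on O6, trans-fused because O6 and the C7 arm are already trans, and the 8,12-lactone cannot form because O8 is acylated.

Step 14
Reactants: 26 lactone
Product: 30 (3S,6R,7R,8R)-3-(tert-butyldimethylsilyloxy)-8-(2-methylpropanoyloxy)germacra-1(10)E,4Z,11(13)-trien-12,6-olide, via lithium lactone enolate 27 (not isolated), via Mannich base 28 (not isolated), via ammonium iodide 29 (not isolated)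
Conditions: LiN(SiMe3)2 (1.15 equiv), THF, −78 °C; [Me2N=CH2]I, −78 to 0 °C; then MeI, MeOH, rt; then aq. NaHCO3, CH2Cl2
Reagents that add atoms: dimethylmethyleneiminium iodide, C=[N+](C)C.[I-]
Why: The lactone α-CH2 is clearly more acidic and less hindered than the tertiary α-CH of the isobutyrate, so the silylamide should enolise only the lactone, and Mannich aminomethylation, quaternisation and mild-base elimination then give the exocyclic methylene without touching C7.

Step 15
Reactants: 30 methylene lactone
Product: 31 (1R,3S,6R,7R,8R,10R)-1,10-epoxy-3-(tert-butyldimethylsilyloxy)-8-(2-methylpropanoyloxy)germacra-4Z,11(13)-dien-12,6-olide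
Conditions: mCPBA, NaHCO3, CH2Cl2, 0 °C
Reagents that add atoms: 3-chloroperbenzoic acid, O=C(OO)c1cccc(Cl)c1
Why: Prilezhaev epoxidation should pick the isolated, electron-rich C1=C10 alkene over C4=C5 (flanked by two C–O bonds) and the conjugated methylene, is stereospecific for the E geometry, and should add to the outer face of the alkene in the lactone-locked ring, the 1R,10R (1β,10α) sense usual for 6,12-germacranolides.

Step 16
Reactants: 31 epoxide
Product: 32 15-hydroxy derivative of 31 (C4=C5 still Z)
Conditions: SeO2 (0.5 equiv), t-BuOOH, CH2Cl2, rt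
Reagents that add atoms: tert-butyl hydroperoxide, CC(C)(C)OO
Why: Riley oxidation in which the ene step puts selenium on C5 and takes hydrogen from the C15 methyl rather than from the oxygen-bearing C3 methine, and the [2,3] shift returns the alkene to C4=C5 with the new CH2OH trans to C6, that is with the ring-cis geometry kept, while C1=C10 is already an epoxide and the conjugated methylene is inert.

Step 17
Reactants: 32 silyl ether
Product: 33 (1R,3S,6R,7R,8R,10R)-1,10-epoxy-3,15-dihydroxy-8-(2-methylpropanoyloxy)germacra-4Z,11(13)-dien-12,6-olide (target)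
Conditions: Bu4NF, AcOH (1:1), THF, 0 °C to rt
Reagents that add atoms: none
Why: Buffered fluoride cleaves the secondary allylic silyl ether near neutral pH, which should spare the epoxide (prone to acid-induced transannular opening), the isobutyrate and the Michael-acceptor lactone.

Compound list
1 | (S)-carvone, (5S)-2-methyl-5-(prop-1-en-2-yl)cyclohex-2-en-1-one | CC(=C)[C@H]1CC=C(C)C(=O)C1 | starting material
2 | (1S,4S,6S)-1-methyl-4-(prop-1-en-2-yl)-7-oxabicyclo[4.1.0]heptan-2-one | CC(=C)[C@H]1C[C@@H]2O[C@]2(C)C(=O)C1 | intermediate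
3 | hydrazone of 2 | CC(=C)[C@H]1C[C@@H]2O[C@]2(C)C(=NN)C1 | intermediate
4 | (1S,5R)-2-methyl-5-(prop-1-en-2-yl)cyclohex-2-en-1-ol (trans-carveol) | CC(=C)[C@H]1C[C@H](O)C(C)=CC1 | intermediate
5 | tert-butyl(dimethyl){[(1S,5R)-2-methyl-5-(prop-1-en-2-yl)cyclohex-2-en-1-yl]oxy}silane | CC(=C)[C@H]1C[C@H](O[Si](C)(C)C(C)(C)C)C(C)=CC1 | intermediate
6 | (4S,6R)-4-(tert-butyldimethylsilyloxy)-3-methyl-6-(prop-1-en-2-yl)cyclohex-2-en-1-one | O=C1C=C(C)[C@@H](O[Si](C)(C)C(C)(C)C)C[C@@H]1C(C)=C | intermediate
7 | 4-methoxybenzyl alcohol | COc1ccc(CO)cc1 | starting material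
8 | trichloroethylene | ClC=C(Cl)Cl | starting material
9 | 1-{[(E)-1,2-dichloroethenyl]oxymethyl}-4-methoxybenzene | COc1ccc(CO/C(Cl)=C\Cl)cc1 | intermediate
10 | lithium 2-(4-methoxybenzyloxy)ethynide | [Li]C#COCc1ccc(OC)cc1 | intermediate
11 | 1-(ethynyloxymethyl)-4-methoxybenzene | C#COCc1ccc(OC)cc1 | intermediate
12 | chlorobis(cyclopentadienyl)[(E)-2-(4-methoxybenzyloxy)ethenyl]zirconium | Cl[Zr](/C=C/OCc1ccc(OC)cc1)(C1C=CC=C1)C1C=CC=C1 | intermediate
13 | 1-{[(E)-2-iodoethenyl]oxymethyl}-4-methoxybenzene | I/C=C/OCc1ccc(OC)cc1 | intermediate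
14 | (E)-2-(4-methoxybenzyloxy)ethenyllithium | [Li]/C=C/OCc1ccc(OC)cc1 | intermediate
15 | (1R,4S,6R)-4-(tert-butyldimethylsilyloxy)-1-[(E)-2-(4-methoxybenzyloxy)ethenyl]-3-methyl-6-(prop-1-en-2-yl)cyclohex-2-en-1-ol | O[C@]1(/C=C/OCc2ccc(OC)cc2)C=C(C)[C@@H](O[Si](C)(C)C(C)(C)C)C[C@@H]1C(C)=C | intermediate
16 | potassium alkoxide of 15 | [K+].[O-][C@]1(/C=C/OCc2ccc(OC)cc2)C=C(C)[C@@H](O[Si](C)(C)C(C)(C)C)C[C@@H]1C(C)=C | intermediate
17 | potassium C6–C7 enolate of 18 (O cis to C8) | C1/C(C)=C/C[C@H](O[Si](C)(C)C(C)(C)C)/C(C)=C\C(\[O-])=C\[C@@H]1OCc2ccc(OC)cc2.[K+] | intermediate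
18 | (2Z,4S,6E,9R)-4-(tert-butyldimethylsilyloxy)-9-(4-methoxybenzyloxy)-3,7-dimethylcyclodeca-2,6-dien-1-one | O=C1/C=C(/C)[C@@H](O[Si](C)(C)C(C)(C)C)C/C=C(\C)C[C@@H](OCc2ccc(OC)cc2)C1 | intermediate
19 | (2Z,4S,6E,9R)-4-(tert-butyldimethylsilyloxy)-9-hydroxy-3,7-dimethylcyclodeca-2,6-dien-1-one | O=C1/C=C(/C)[C@@H](O[Si](C)(C)C(C)(C)C)C/C=C(\C)C[C@@H](O)C1 | intermediate
20 | tert-butyl bromoacetate | BrCC(=O)OC(C)(C)C | starting material
21 | dilithium C8 alkoxide C6–C7 enolate of 19 | C1/C(C)=C/C[C@H](O[Si](C)(C)C(C)(C)C)/C(C)=C\C(\[O-])=C\[C@@H]1[O-].[Li+].[Li+] | intermediate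
22 | (3S,7R,8R) C7-(tert-butoxycarbonylmethyl) derivative of 19, arm cis to the C8 hydroxyl | O=C1/C=C(/C)[C@@H](O[Si](C)(C)C(C)(C)C)C/C=C(\C)C[C@@H](O)[C@H]1CC(=O)OC(C)(C)C | intermediate
23 | isobutyraldehyde (2-methylpropanal) | CC(C)C=O | starting material
24 | O8 hemiacetal of 22 with isobutyraldehyde (samarium-bound in the flask) | O=C1/C=C(/C)[C@@H](O[Si](C)(C)C(C)(C)C)C/C=C(\C)C[C@@H](OC(O)C(C)C)[C@H]1CC(=O)OC(C)(C)C | intermediate
25 | (3S,6R,7S,8R) C6 alcohol, O8 2-methylpropanoate, C7-CH2CO2t-Bu | O[C@@H]1/C=C(/C)[C@@H](O[Si](C)(C)C(C)(C)C)C/C=C(\C)C[C@@H](OC(=O)C(C)C)[C@H]1CC(=O)OC(C)(C)C | intermediate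
26 | (3S,6R,7R,8R) trans-fused 6,12-lactone, 3-OTBS, 8-O-isobutyrate, 1(10)E,4Z-diene | C1C(=O)O[C@@H]2/C=C(/C)[C@@H](O[Si](C)(C)C(C)(C)C)C/C=C(\C)C[C@@H](OC(=O)C(C)C)[C@@H]12 | intermediate
27 | lithium enolate of lactone 26 | C1=C([O-])O[C@@H]2/C=C(/C)[C@@H](O[Si](C)(C)C(C)(C)C)C/C=C(\C)C[C@@H](OC(=O)C(C)C)[C@@H]12.[Li+] | intermediate
28 | C11-(dimethylaminomethyl) lactone (Mannich base) | CN(C)CC1C(=O)O[C@@H]2/C=C(/C)[C@@H](O[Si](C)(C)C(C)(C)C)C/C=C(\C)C[C@@H](OC(=O)C(C)C)[C@@H]12 | intermediate
29 | trimethylammonium iodide of 28 | C[N+](C)(C)CC1C(=O)O[C@@H]2/C=C(/C)[C@@H](O[Si](C)(C)C(C)(C)C)C/C=C(\C)C[C@@H](OC(=O)C(C)C)[C@@H]12.[I-] | intermediate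
30 | (3S,6R,7R,8R)-3-(tert-butyldimethylsilyloxy)-8-(2-methylpropanoyloxy)germacra-1(10)E,4Z,11(13)-trien-12,6-olide | C=C1C(=O)O[C@@H]2/C=C(/C)[C@@H](O[Si](C)(C)C(C)(C)C)C/C=C(\C)C[C@@H](OC(=O)C(C)C)[C@@H]12 | intermediate
31 | (1R,3S,6R,7R,8R,10R)-1,10-epoxy-3-(tert-butyldimethylsilyloxy)-8-(2-methylpropanoyloxy)germacra-4Z,11(13)-dien-12,6-olide | C=C1C(=O)O[C@@H]2/C=C(/C)[C@@H](O[Si](C)(C)C(C)(C)C)C[C@H]3O[C@]3(C)C[C@@H](OC(=O)C(C)C)[C@@H]12 | intermediate
32 | 15-hydroxy derivative of 31 | C=C1C(=O)O[C@@H]2/C=C(/CO)[C@@H](O[Si](C)(C)C(C)(C)C)C[C@H]3O[C@]3(C)C[C@@H](OC(=O)C(C)C)[C@@H]12 | intermediate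
33 | (1R,3S,6R,7R,8R,10R)-1,10-epoxy-3,15-dihydroxy-8-(2-methylpropanoyloxy)germacra-4Z,11(13)-dien-12,6-olide | C=C1C(=O)O[C@@H]2/C=C(/CO)[C@@H](O)C[C@H]3O[C@]3(C)C[C@@H](OC(=O)C(C)C)[C@@H]12 | target

Total step count: 17. Longest linear sequence: 14 steps, from 1 through steps 1–4 and 8–17; steps 5–7 prepare the alkenyl iodide.

Steps most likely to fail

Step 9. The potassium enolate has to survive at the temperature the rearrangement needs; once the ring flexes so that the C8–O bond lines up with the enolate π system the ether is expelled, and leakage through a boat or through the ring alkene would erode C8 and the ring size. The fallback sets out from 15 and comes back at 18. The same [3,3] expansion is run without any enolate, as a divalent-palladium-catalysed oxy-Cope rearrangement (PdCl2(PhCN)2, 10 mol %, THF, rt). The metal-bound enol ether is attacked at C8 by the isopropenyl terminus C9 through a chair-like cyclohexyl cation stabilised at the tertiary C10, and fragmentation of C1–C6 releases the enol of 18. No compound outside the list is formed (F0).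

Step 11. Deprotonation next to an oxido-bearing carbon is slow, so the amide may instead take a γ-hydrogen of the enone (C15) or the aldolate may open by retro-aldol on warming; the facial bias also rests on a lithium chelate. The fallback sets out from 19 and comes back at 22. O8 and the enol oxygen on C6 are tied together covalently: t-Bu2Si(OTf)2 and Et3N in CH2Cl2 should give the cyclic di-tert-butylsilylene enol ether F1, in which the enol can only be C6=C7 and the C8–O bond is held in the enol plane. Copper-catalysed cyclopropanation with tert-butyl diazoacetate (Cu(acac)2, CH2Cl2) on the face opposite C9 gives the siloxycyclopropane ester F2. Et3N·3HF at 0 °C then opens the donor–acceptor cyclopropane and removes the silylene to give 22.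

Step 16. The ene step is slow at an alkene flanked by two C–O bonds, and under the longer or warmer treatment then needed the exocyclic methylene lactone is consumed by conjugate addition and the alcohol over-oxidises. The fallback sets out from 26 and comes back at 32; the order is changed so that the allylic oxidation runs before the Michael acceptor exists. mCPBA converts 26 into the 1,10-epoxy lactone F3, and stoichiometric SeO2 with pyridine in dioxane at 50 °C gives the C15 alcohol F4. Methylenation as in step 14, but with 2.3 equiv of LiN(SiMe3)2, proceeds through the dilithium alkoxide enolate F5, the Mannich base F6 and the ammonium iodide F7 to give 32.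

Further compounds
F0 | step 9 | none | none
F1 | step 11 | cyclic di-tert-butylsilylene enol ether of 19 (O6–Si–O8, C6=C7) | C1/C(C)=C/C[C@H](O[Si](C)(C)C(C)(C)C)/C(C)=C\C(\O2)=C\[C@@H]1O[Si]2(C(C)(C)C)C(C)(C)C
F2 | step 11 | siloxycyclopropane tert-butyl ester from F1 (C6–C7–C11 ring, C11 opposite C9, C11 configuration open) | C1/C(C)=C/C[C@H](O[Si](C)(C)C(C)(C)C)/C(C)=C\[C@]23O[Si](C(C)(C)C)(C(C)(C)C)O[C@H]1[C@H]2C3C(=O)OC(C)(C)C
F3 | step 16 | (1R,10R)-1,10-epoxide of lactone 26 | C1C(=O)O[C@@H]2/C=C(/C)[C@@H](O[Si](C)(C)C(C)(C)C)C[C@H]3O[C@]3(C)C[C@@H](OC(=O)C(C)C)[C@@H]12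
F4 | step 16 | 15-hydroxy derivative of F3 | C1C(=O)O[C@@H]2/C=C(/CO)[C@@H](O[Si](C)(C)C(C)(C)C)C[C@H]3O[C@]3(C)C[C@@H](OC(=O)C(C)C)[C@@H]12
F5 | step 16 | dilithium C15 alkoxide lactone enolate of F4 | C1=C([O-])O[C@@H]2/C=C(/C[O-])[C@@H](O[Si](C)(C)C(C)(C)C)C[C@H]3O[C@]3(C)C[C@@H](OC(=O)C(C)C)[C@@H]12.[Li+].[Li+]
F6 | step 16 | C11-(dimethylaminomethyl) derivative of F4 | CN(C)CC1C(=O)O[C@@H]2/C=C(/CO)[C@@H](O[Si](C)(C)C(C)(C)C)C[C@H]3O[C@]3(C)C[C@@H](OC(=O)C(C)C)[C@@H]12
F7 | step 16 | trimethylammonium iodide of F6 | C[N+](C)(C)CC1C(=O)O[C@@H]2/C=C(/CO)[C@@H](O[Si](C)(C)C(C)(C)C)C[C@H]3O[C@]3(C)C[C@@H](OC(=O)C(C)C)[C@@H]12.[I-]
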